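A leftover was my way in: after 20.0 h the blue run still held 40.6% of its starting material, and the amber run 63.0%. In these closed, stirred flasks, starting material met reagent and gave intermediate and released group. Target and side product appeared in the readings as well. Two new flasks, spring and noon, were to be forecast at 40 h.

all flasks: starting material 0.010 M

| charge | reagent | remark | time |
|---|---|---|---|
| amber | 1.3 equiv | run made earlier |  |
| blue | 2.5 equiv | run made earlier |  |
| spring | 2.00 equiv |  | 40 h |
| noon | 1.00 equiv |  | 40 h |

| run | time / h | intermediate / % | side product / % | target / % | starting material / % |
|---|---|---|---|---|---|
| amber | 2.50 | 5.1 | 0.2 | 0.6 | 94.5 |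
| amber | 8.00 | 13.0 | 0.8 | 2.4 | 82.7 |
| amber | 12.0 | 16.7 | 2.5 | 4.2 | 75.2 |
| amber | 20.0 | 21.5 | 5.3 | 9.1 | 63.0 |
| blue | 1.50 | 6.4 | 0.3 | 0.5 | 93.8 |
| blue | 4.00 | 14.3 | 0.9 | 1.4 | 83.9 |
| blue | 8.00 | 23.2 | 2.0 | 3.9 | 70.3 |
| blue | 20.0 | 34.9 | 7.6 | 13.6 | 40.6 |

(readings scatter by 0.3 percentage points)

1. which of these there is most of at the end, counted by the starting material in it, spring (intermediate / target / side product / starting material)
2. which of these there is most of at the end, counted by the starting material in it, noon (intermediate / target / side product / starting material)
3. how much there is at the end of the one of these that leads, in percent of the starting material charged: spring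
4. how much there is at the end of the one of these that leads, in percent of the starting material charged: noon

- candidate steps: starting material + reagent -> intermediate + released group; intermediate <-> target; intermediate <-> isomer of the product; starting material + released group -> side product; target -> over-reaction product
- a reading of intermediate is of its free form alone

I counted turnovers. The turnover count is the natural logarithm of charged over left. I took it to grow with the charged reagent concentration times the hours, a pseudo-first-order reckoning. The count per unit of that product is my turnover constant, and the blue run gave 1.80 L mol⁻¹ h⁻¹. The amber run, with a different charge, gave 1.78 L mol⁻¹ h⁻¹, so the constant passed a check. It folds the starting material taken by the side product into the same number.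

Then I turned the settings by hand, starting from the amber run at 20.0 h. For raising just the reagent to 2.00 equiv, my count gave a leftover of 48.7%. For raising just the time to 40 h, it gave 39.2%. Both together are spring, with a count of 1.44, and my estimate for its leftover was 23.6%. Noon, at 1.00 equiv, has a count of 0.721, and my estimate for its leftover was 48.6%. The starting concentration sits in the same product, since the equivalents ride on it, but both runs stood at 0.010 M, so the readings did not test that. The count does not split the reacted part, so I had no figure of my own for the intermediate.

The forecast named intermediate at 28% for spring and starting material at 49.5% for noon. Of spring it said: “intermediate leads narrowly, and target could overtake it”.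

Spring gave intermediate at 33.7%, with starting material at 23.6%, and noon gave starting material at 48.8%. From the amber run's 62.5% of starting material at its last reading, scatter aside, changing just the reagent to that of spring gave 48.5%, and changing just the time to that of spring gave 39.3%.

    starting material + reagent → intermediate + released group (k = 0.0294 L mol⁻¹ min⁻¹)
    intermediate ⇌ target (K = 0.830, k = 7.13 × 10⁻⁴ min⁻¹)
    intermediate ⇌ isomer of the product (K = 88.8, k = 1.10 × 10⁻⁴ min⁻¹)
    starting material + released group → side product (k = 0.0397 L mol⁻¹ min⁻¹)
    target → over-reaction product (k = 5.77 × 10⁻⁷ min⁻¹)

Spring kept less starting material than noon, and the main reason is the difference in equivalents: with that difference taken away, spring holds 48.8% of its starting material instead of 23.6%. The turnover constant of 1.80 L mol⁻¹ h⁻¹ then went to one more flask, like spring but charged with 0.0060 M of starting material. Its count is 0.865, which gives an estimated leftover of 42.1%, and that flask held 41.9% of its starting material.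

The numbers in the tables were computed for an exercise; the scatter is artificial.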